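**Retrosynthetic overview**

1. The ester comes last: target 22 ⇐ epoxy diol 20 + 3,4-dimethoxybenzoyl chloride 21 (acylation of O8); 20 ⇐ bis-silyl epoxide 19.
2. 19 ⇐ monocyclic thiolanium salt 16: one base-induced operation forms the C3–C4 bond (closing the cyclopentane C1–C2–C3–C4–C5) and then the C3–O bond (closing the oxirane), an intramolecular sulfonium-ylide epoxidation.
3. Enabling feature: C3–C4 is the bond shared by the five-membered ring and the oxirane; C4 (O, CH3, C5) is a masked acetyl group on C5 and C3 (O, H, C2) a masked ylide carbon at the end of a two-carbon chain on C1, the two chains being trans on the seven-membered ring.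
4. 16 ⇐ allylic alcohol 7 by Ueno–Stork radical cyclisation from O10 (C1–C2 bond cis to O10 through a temporary oxolane acetal) with isocyanide capture at C5 (trans); 7 ⇐ enone 6 (MeLi/CeCl3).
5. 6 ⇐ meso oxabicycle 1 by palladium-catalysed enantioselective ring opening with iPr2Zn (sets C7, C8). Ring order: seven-membered ring (from 1), temporary oxolane (steps 7–8), then cyclopentane and oxirane together (step 12).

Key step: step 12

Remark: all carbons keep the guaiane numbers of the target (ring C1, C5–C10; C2–C3 is the chain on C1; C4 is the carbon on C5), β is the face of the seven-membered ring carrying the C10 hydroxyl, O8 and the isopropyl group, and the Tol-BINAP enantiomer in step 2 is assigned by a test reaction.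

**Route**

Step 1
Reactants: 1 8-oxabicyclo[3.2.1]oct-6-en-3-one
Product: 2 meso ethylene ketal of 1
Conditions: (TMSOCH2)2, TMSOTf (cat.), CH2Cl2, −78 °C
Reagents that add atoms: 1,2-bis(trimethylsilyloxy)ethane, C[Si](C)(C)OCCO[Si](C)(C)C
Why: Aprotic silyl-triflate-catalysed ketalisation should mask the ketone without the protic acid that could open the β-alkoxy ketone, and it keeps the mirror plane needed for the desymmetrisation.

Step 2
Reactants: 2 meso ethylene ketal
Product: 3 cis-8-isopropyl-cycloheptenol ketal
Conditions: iPr2Zn (2 equiv), Pd(MeCN)2Cl2 (5 mol %), Tol-BINAP (5.5 mol %, the enantiomer that gives 3), Zn(OTf)2 (10 mol %), ClCH2CH2Cl, 40 °C; aq. NH4Cl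
Reagents that add atoms: diisopropylzinc, CC(C)[Zn]C(C)C
Why: Palladium-catalysed enantioselective alkylative ring opening of a meso oxabicyclic alkene with a dialkylzinc: exo carbopalladation by the cationic isopropylpalladium species followed by β-oxygen elimination should deliver the isopropyl group cis to the new hydroxyl (C7/C8), the ligand choosing between the two enantiotopic alkene carbons.

Step 3
Reactants: 3 cis-cycloheptenol ketal
Product: 4 TBS ether of 3
Conditions: TBSCl, imidazole, DMF, 40 °C
Reagents that add atoms: tert-butyldimethylsilyl chloride, CC(C)(C)[Si](C)(C)Cl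
Why: Imidazole-promoted silylation of the secondary alcohol; the bulky silyl ether is later the stereocontrol element of step 5 and the only hydroxyl protection needed until step 13.

Step 4
Reactants: 4 TBS ether ketal
Product: 6 conjugated enone (5R,6R)-6-(TBSO)-5-isopropylcyclohept-2-en-1-one, via β,γ-unsaturated ketone 5 (not isolated)
Conditions: PPTS, acetone–H2O, 50 °C; then Et3N (0.5 equiv), CH2Cl2, rt
Reagents that add atoms: water, O
Why: Mild acid hydrolysis of the dioxolane followed by amine-mediated migration of the β,γ double bond into conjugation (thermodynamic control) should place the alkene between C1 and C5; the β-silyloxy group is a poor leaving group under these conditions.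

Step 5
Reactants: 6 conjugated enone
Product: 7 tertiary allylic alcohol (10S)
Conditions: MeLi, CeCl3, THF, −78 °C
Reagents that add atoms: methyllithium, [Li]C
Why: Organocerium 1,2-addition (no conjugate addition or enolisation); the cis 7,8-substituents cannot both be pseudoequatorial, so the OTBS group on C8 should sit pseudoaxial and screen the β face of the carbonyl, methyl entering from the α face and leaving the new hydroxyl cis to O8.

Step 6
Reactants: 7 tertiary allylic alcohol
Product: 8 mixed bromoacetal at O10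
Conditions: ethyl vinyl ether (5 equiv), NBS, CH2Cl2, −40 → 0 °C
Reagents that add atoms: ethyl vinyl ether, C=COCC; N-bromosuccinimide, O=C1CCC(=O)N1Br
Why: Bromoacetalisation (the first half of the Ueno–Stork sequence): the bromonium ion of the vinyl ether is captured by the tertiary hydroxyl; the acetal carbon forms as both epimers, which converge in step 8.

Step 7
Reactants: 8 mixed bromoacetal
Product: 9 cis-fused oxolane acetal nitrile
Conditions: Bu3SnH (slow addition), t-BuNC (20 equiv), AIBN (cat.), PhH (0.02 M), 80 °C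
Reagents that add atoms: tert-butyl isocyanide, [C-]#[N+]C(C)(C)C
Why: Ueno–Stork radical cyclisation with isocyanide trapping: the primary radical closes 5-exo onto C1 through a necessarily cis-fused oxolane (C2 cis to O10), and the resulting C5 radical should be captured by the isocyanide on the face away from the new ring and the C7 isopropyl group (C1/C5 trans), loss of tert-butyl radical giving the nitrile.

Step 8
Reactants: 9 oxolane acetal nitrile
Product: 11 diol nitrile, via lactol 10 (not isolated)
Conditions: 0.5 M HCl, THF, rt; then NaHCO3, NaBH4, MeOH, 0 °C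
Reagents that add atoms: water, O
Why: Acid hydrolysis of the mixed acetal and borohydride reduction of the open hydroxy-aldehyde form of the lactol remove the temporary ring; the nitrile is inert to NaBH4 and both acetal epimers give the same diol.

Step 9
Reactants: 11 diol nitrile
Product: 12 bis-TES ether
Conditions: TESOTf (2.5 equiv), 2,6-lutidine, CH2Cl2, −78 → 0 °C
Reagents that add atoms: triethylsilyl triflate, CC[Si](CC)(CC)OS(=O)(=O)C(F)(F)F
Why: The silyl triflate silylates both the primary and the hindered tertiary hydroxyl, so that O10 cannot later attack C3.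

Step 10
Reactants: 12 bis-TES ether nitrile
Product: 14 keto alcohol with tertiary OTES, via N-lithio ketimine 13 (not isolated)
Conditions: MeLi (3 equiv), Et2O, −78 → 0 °C; then 1 M HCl, THF, 0 °C
Reagents that add atoms: methyllithium, [Li]C; water, O
Why: Methyllithium adds once to the nitrile (the N-lithio ketimine resists a second addition); dilute acid should hydrolyse it to the methyl ketone and cleave the unhindered primary TES ether, while the tertiary TES and secondary TBS ethers remain.

Step 11
Reactants: 14 keto alcohol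
Product: 16 thiolanium triflate, via primary triflate 15 (not isolated)
Conditions: Tf2O, 2,6-lutidine, CH2Cl2, −78 °C; then tetrahydrothiophene (10 equiv), −78 → 0 °C
Reagents that add atoms: triflic anhydride, O=S(=O)(OS(=O)(=O)C(F)(F)F)C(F)(F)F; tetrahydrothiophene, C1CCSC1
Why: Triflation of the primary alcohol and in situ SN2 S-alkylation of the sulfide (sulfonium salt formation); sulfur, by far the best nucleophile present and used in excess, should outrun participation by the neighbouring silyl ether or ketone oxygen.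

Step 12
Reactants: 16 thiolanium triflate
Product: 19 bis-silyl 3,4-epoxyguaiane, via sulfonium ylide 17 (not isolated), via betaine 18 (not isolated)
Conditions: KOtBu (1.1 equiv), THF (0.01 M), −40 → 0 °C
Reagents that add atoms: none
Why: KOtBu removes a proton from C3 (α to S+) to give ylide 17, whose C3 adds to the C4 carbonyl (5-exo-trig, closing the cyclopentane through the C3–C4 bond) to give betaine 18, and the C4 alkoxide then displaces tetrahydrothiophene from C3 with inversion (3-exo-tet), closing the oxirane. The closest known reaction type is the Corey–Chaykovsky epoxidation run intramolecularly on an ω-sulfonio ketone (epoxy-annulation), here on two chains held trans on the cycloheptane. The ring fusion (C1, C5) is already trans in 16; at C4 the trans-fused half-chair fixes the sense of the C3–C4–C5–C1 torsion, so the carbonyl can only put O syn to C6 with CH3 syn to H5 or the reverse, and the first avoids the CH3/C6 eclipsing interaction and matches the favoured acetyl conformer, which should give the α-oxygen and β-methyl at C4. At C3 only the betaine with S+ anti to O− can close, and inversion puts the oxirane oxygen on the α face there too (cis-fused oxirane). The step needs deprotonation at C3 rather than ketone enolisation or deprotonation of the thiolane ring: the S+–CH2 protons are the most acidic, proton exchange between ylides is fast and only the C3 ylide has a five-membered transition state, while the silyl group on O10 prevents an alkoxide from displacing the sulfonium group.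

Step 13
Reactants: 19 bis-silyl epoxide
Product: 20 epoxy diol
Conditions: TBAF (4 equiv), THF, 0 °C → rt
Reagents that add atoms: none
Why: Fluoride cleaves the secondary TBS and the tertiary TES ether in one operation under non-acidic conditions that the trisubstituted epoxide should tolerate.

Step 14
Reactants: 20 epoxy diol; 21 3,4-dimethoxybenzoyl chloride
Product: 22 target
Conditions: Et3N, DMAP (cat.), CH2Cl2, 0 °C → rt
Reagents that add atoms: none
Why: DMAP-catalysed acylation of the secondary C8 hydroxyl; the tertiary C10 hydroxyl should not react under these conditions.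

**Compound list**

1 | 8-oxabicyclo[3.2.1]oct-6-en-3-one (meso, 1R,5S) | O=C1C[C@H]2C=C[C@@H](C1)O2 | starting material
2 | (1R,5S)-spiro[8-oxabicyclo[3.2.1]oct-6-ene-3,2'-[1,3]dioxolane] (meso) | C1COC2(O1)C[C@H]3C=C[C@@H](C2)O3 | intermediate
3 | (7R,8S)-8-(propan-2-yl)-1,4-dioxaspiro[4.6]undec-9-en-7-ol (isopropyl and hydroxyl cis) | O[C@@H]1CC2(OCCO2)C/C=C\[C@@H]1C(C)C | intermediate
4 | tert-butyl(dimethyl){[(7R,8S)-8-(propan-2-yl)-1,4-dioxaspiro[4.6]undec-9-en-7-yl]oxy}silane | CC(C)(C)[Si](C)(C)O[C@@H]1CC2(OCCO2)C/C=C\[C@@H]1C(C)C | intermediate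
5 | (5S,6R)-6-[(tert-butyldimethylsilyl)oxy]-5-(propan-2-yl)cyclohept-3-en-1-one | CC(C)(C)[Si](C)(C)O[C@@H]1CC(=O)C/C=C\[C@@H]1C(C)C | intermediate (not isolated)
6 | (5R,6R)-6-[(tert-butyldimethylsilyl)oxy]-5-(propan-2-yl)cyclohept-2-en-1-one | CC(C)(C)[Si](C)(C)O[C@@H]1CC(=O)/C=C\C[C@@H]1C(C)C | intermediate
7 | (1S,5R,6R)-6-[(tert-butyldimethylsilyl)oxy]-1-methyl-5-(propan-2-yl)cyclohept-2-en-1-ol | CC(C)(C)[Si](C)(C)O[C@@H]1C[C@](C)(O)/C=C\C[C@@H]1C(C)C | intermediate
8 | tert-butyl{[(1R,2R,6S)-6-(2-bromo-1-ethoxyethoxy)-6-methyl-2-(propan-2-yl)cyclohept-4-en-1-yl]oxy}dimethylsilane (both epimers at the acetal carbon) | CC(C)(C)[Si](C)(C)O[C@@H]1C[C@](C)(OC(CBr)OCC)/C=C\C[C@@H]1C(C)C | intermediate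
9 | (3aR,4S,6R,7R,8aS)-7-[(tert-butyldimethylsilyl)oxy]-2-ethoxy-8a-methyl-6-(propan-2-yl)octahydro-2H-cyclohepta[b]furan-4-carbonitrile (both epimers at C2 of the furan ring) | CC(C)(C)[Si](C)(C)O[C@@H]1C[C@]2(C)OC(OCC)C[C@@H]2[C@@H](C#N)C[C@@H]1C(C)C | intermediate
10 | (3aR,4S,6R,7R,8aS)-7-[(tert-butyldimethylsilyl)oxy]-2-hydroxy-8a-methyl-6-(propan-2-yl)octahydro-2H-cyclohepta[b]furan-4-carbonitrile (lactol, both epimers) | CC(C)(C)[Si](C)(C)O[C@@H]1C[C@]2(C)OC(O)C[C@@H]2[C@@H](C#N)C[C@@H]1C(C)C | intermediate (not isolated)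
11 | (1S,2R,3S,5R,6R)-5-[(tert-butyldimethylsilyl)oxy]-3-hydroxy-2-(2-hydroxyethyl)-3-methyl-6-(propan-2-yl)cycloheptane-1-carbonitrile | CC(C)(C)[Si](C)(C)O[C@@H]1C[C@](C)(O)[C@H](CCO)[C@@H](C#N)C[C@@H]1C(C)C | intermediate
12 | (1S,2R,3S,5R,6R)-5-[(tert-butyldimethylsilyl)oxy]-3-methyl-6-(propan-2-yl)-3-[(triethylsilyl)oxy]-2-{2-[(triethylsilyl)oxy]ethyl}cycloheptane-1-carbonitrile | CC(C)(C)[Si](C)(C)O[C@@H]1C[C@](C)(O[Si](CC)(CC)CC)[C@H](CCO[Si](CC)(CC)CC)[C@@H](C#N)C[C@@H]1C(C)C | intermediate
13 | N-lithio methyl ketimine from 12 (C4 carries CH3 and =N–Li; ring stereocentres as in 12) | CC(C)(C)[Si](C)(C)O[C@@H]1C[C@](C)(O[Si](CC)(CC)CC)[C@H](CCO[Si](CC)(CC)CC)[C@@H](C(C)=N[Li])C[C@@H]1C(C)C | intermediate (not isolated)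
14 | 1-[(1S,2R,3S,5R,6R)-5-[(tert-butyldimethylsilyl)oxy]-2-(2-hydroxyethyl)-3-methyl-6-(propan-2-yl)-3-[(triethylsilyl)oxy]cycloheptyl]ethan-1-one | CC(C)(C)[Si](C)(C)O[C@@H]1C[C@](C)(O[Si](CC)(CC)CC)[C@H](CCO)[C@@H](C(C)=O)C[C@@H]1C(C)C | intermediate
15 | primary trifluoromethanesulfonate of 14 (at O of C3) | CC(C)(C)[Si](C)(C)O[C@@H]1C[C@](C)(O[Si](CC)(CC)CC)[C@H](CCOS(=O)(=O)C(F)(F)F)[C@@H](C(C)=O)C[C@@H]1C(C)C | intermediate (not isolated)
16 | 1-{2-[(1R,2S,4R,5R,7S)-7-acetyl-4-[(tert-butyldimethylsilyl)oxy]-2-methyl-5-(propan-2-yl)-2-[(triethylsilyl)oxy]cycloheptyl]ethyl}thiolan-1-ium trifluoromethanesulfonate | CC(C)(C)[Si](C)(C)O[C@@H]1C[C@](C)(O[Si](CC)(CC)CC)[C@H](CC[S+]2CCCC2)[C@@H](C(C)=O)C[C@@H]1C(C)C.[O-]S(=O)(=O)C(F)(F)F | intermediate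
17 | sulfonium ylide of 16 (carbanion at C3) | CC(C)(C)[Si](C)(C)O[C@@H]1C[C@](C)(O[Si](CC)(CC)CC)[C@H](C[CH-][S+]2CCCC2)[C@@H](C(C)=O)C[C@@H]1C(C)C | intermediate (not isolated)
18 | betaine: trans-fused guaiane with C4 alkoxide (α) and C3 thiolanium (β), 4-methyl β | CC(C)(C)[Si](C)(C)O[C@@H]1C[C@](C)(O[Si](CC)(CC)CC)[C@@H]2C[C@H]([S+]3CCCC3)[C@@](C)([O-])[C@H]2C[C@@H]1C(C)C | intermediate (not isolated)
19 | (1R,3R,4S,5S,7R,8R,10S)-8-[(tert-butyldimethylsilyl)oxy]-3,4-epoxy-10-[(triethylsilyl)oxy]guaiane | CC(C)(C)[Si](C)(C)O[C@@H]1C[C@](C)(O[Si](CC)(CC)CC)[C@@H]2C[C@H]3O[C@@]3(C)[C@H]2C[C@@H]1C(C)C | intermediate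
20 | (1R,3R,4S,5S,7R,8R,10S)-3,4-epoxyguaiane-8,10-diol | O[C@@H]1C[C@](C)(O)[C@@H]2C[C@H]3O[C@@]3(C)[C@H]2C[C@@H]1C(C)C | intermediate
21 | 3,4-dimethoxybenzoyl chloride | COc1ccc(C(=O)Cl)cc1OC | starting material
22 | (1R,3R,4S,5S,7R,8R,10S)-3,4-epoxy-10-hydroxyguaian-8-yl 3,4-dimethoxybenzoate (CNP0304846.1) | COc1ccc(C(=O)O[C@@H]2C[C@](C)(O)[C@@H]3C[C@H]4O[C@@]4(C)[C@H]3C[C@@H]2C(C)C)cc1OC | target

**Step count and risks**

Total step count: 14. Longest linear sequence: 14 steps (1 → 22).

Steps most likely to fail:

Step 12. The methyl ketone may be enolised in competition with ylide formation (leading to aldol products or C/O-alkylation by the sulfonium carbon), the thiolane ring may be deprotonated instead of C3, Hofmann-type elimination may occur, or the facial selectivity at C4 may be poor.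

Step 2. β-Hydride elimination from the isopropylpalladium intermediate may lead to reductive ring opening instead of isopropyl transfer, or the enantioselectivity with the secondary alkylzinc may be low. Fallback (sets out from 2, returns at 6): rhodium-catalysed asymmetric ring opening with isopropenylboronic acid pinacol ester ([Rh(cod)Cl]2, PPF-P(t-Bu)2 of the handedness that delivers the (7R,8R) product, Cs2CO3, THF–H2O) should give the cis isopropenyl cycloheptenol ketal F1. Silylation (TBSCl, imidazole) gives the silyl ether F2, and ketal hydrolysis with conjugation as in step 4 gives the isopropenyl enone F3. Hydrogenation with RhCl(PPh3)3 and H2, which should reduce the 1,1-disubstituted alkene and spare the conjugated ring alkene, arrives at 6.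

Step 5. The 1,2-addition may show poor facial selectivity, with attack syn to O8 giving the C10 epimer. Fallback (sets out from 6, returns at 7): Wittig methylenation (Ph3P=CH2, THF) gives the exocyclic diene F4 and TBAF frees the homoallylic alcohol F5. Hydroxyl-directed epoxidation with VO(acac)2 and t-BuOOH should epoxidise the exocyclic alkene cis to O8, giving the spiro-epoxide F6. LiBHEt3 opens it at the primary carbon to the diol F7 with the 10-hydroxyl cis to O8, and selective silylation of the secondary hydroxyl (TBSCl, imidazole, DMF) arrives at 7.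

Further compounds
F1 | step 2 | (7R,8R)-8-(prop-1-en-2-yl)-1,4-dioxaspiro[4.6]undec-9-en-7-ol (isopropenyl and hydroxyl cis) | O[C@@H]1CC2(OCCO2)C/C=C\[C@@H]1C(C)=C
F2 | step 2 | tert-butyldimethylsilyl ether of F1 | CC(C)(C)[Si](C)(C)O[C@@H]1CC2(OCCO2)C/C=C\[C@@H]1C(C)=C
F3 | step 2 | (5R,6R)-6-[(tert-butyldimethylsilyl)oxy]-5-(prop-1-en-2-yl)cyclohept-2-en-1-one | CC(C)(C)[Si](C)(C)O[C@@H]1CC(=O)/C=C\C[C@@H]1C(C)=C
F4 | step 5 | 10-methylidene analogue of 6: tert-butyldimethylsilyl ether of (7R,8R)-7-isopropyl-10-methylidenecyclohept-1(5)-en-8-ol (guaiane numbering) | CC(C)(C)[Si](C)(C)O[C@@H]1CC(=C)/C=C\C[C@@H]1C(C)C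
F5 | step 5 | free alcohol of F4 (7R,8R) | O[C@@H]1CC(=C)/C=C\C[C@@H]1C(C)C
F6 | step 5 | spiro-epoxide of F5 at C10 with the oxirane oxygen cis to the 8-hydroxyl (7R,8R,10S) | O[C@@H]1C[C@@]2(CO2)/C=C\C[C@@H]1C(C)C
F7 | step 5 | (1S,5R,6R)-1-methyl-5-(propan-2-yl)cyclohept-2-ene-1,6-diol | O[C@@H]1C[C@](C)(O)/C=C\C[C@@H]1C(C)C
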